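**Assumptions (one line each)**
- (S)-Terpinen-4-ol is available enantiopure from tea-tree oil.
- The β-hydroxy aldehyde from the amine-catalysed aldol can be intercepted by in-situ NaBH4 before it dehydrates.
- The hindered secondary alcohol of jaeschkeanadiol (16) is acylated selectively over the tertiary one, and an aryl acetate is cleaved without touching the alkyl benzoate.

**Retrosynthetic overview**
1. Ferutinine (19) is the p-hydroxybenzoate of jaeschkeanadiol (16), made by acylation of the secondary alcohol.
2. The seven-membered ring, with its trisubstituted ring alkene, comes from ring-closing metathesis of allyl/methallyl diene 15. 15 comes from chelation-controlled methallylation of hydroxy-aldehyde 13, which sets the carbinol carbon (CH-OAr).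
3. The quaternary methyl-bearing ring-fusion carbon is forged in the key photoredox step: deoxygenative allylation of a tertiary cyclopentyl oxalate, trans to the adjacent CH2OTES group.
4. The cyclopentane comes from an intramolecular aldol of the keto-aldehyde obtained by ozonolysis of (S)-terpinen-4-ol TES ether. The C(OH)iPr stereocentre is the only one bought chiral.
5. Rings are formed in the order cyclopentane (aldol), then cycloheptene (RCM).

**Route**

Step 1
Reactants: 1 (S)-terpinen-4-ol; 2 triethylsilyl triflate
Product: 3 (S)-1-isopropyl-4-methylcyclohex-3-en-1-yl triethylsilyl ether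
Conditions: 2, 2,6-lutidine, CH2Cl2, −78 → 0 °C
Reagents that add atoms: triethylsilyl triflate, CC[Si](CC)(CC)OS(=O)(=O)C(F)(F)F
Why: Silylation of the tertiary alcohol blocks later retro-aldol, β-elimination and oxalate formation at this oxygen. The stereocentre is untouched.

Step 2
Reactants: 3
Product: 4 (S)-3-isopropyl-6-oxo-3-(triethylsilyloxy)heptanal
Conditions: O3, CH2Cl2/MeOH, −78 °C; then Me2S, −78 °C → rt
Reagents that add atoms: ozone, [O-][O+]=O
Why: Ozonolysis (Criegee) cleaves the trisubstituted ring alkene to the methyl ketone and aldehyde, giving the 6-oxoheptanal pattern needed for a five-ring aldol.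

Step 3
Reactants: 4
Product: 5 cyclopentane diol: C(OH)(CH3) carbon (d), CH-CH2OH carbon (e) and C(OTES)(iPr) carbon (k) adjacent. CH2OH is trans to iPr and cis to OTES; d-epimer mixture.
Conditions: pyrrolidine (10 mol%), AcOH (10 mol%), CH2Cl2, 0 °C; then NaBH4, MeOH, 0 °C (one pot)
Reagents that add atoms: none
Why: Enamine-catalysed intramolecular aldol through the aldehyde enamine onto the methyl ketone (5-ring closure). The new CH(CHO) centre sets trans to the larger iPr group. The d-carbinol epimers are irrelevant because d becomes a radical later. NaBH4 traps the β-hydroxy aldehyde as the primary alcohol before dehydration.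

Step 4
Reactants: 5; 6 triethylsilyl chloride
Product: 7 primary TES ether of 5 (tertiary d-OH free)
Conditions: 6, imidazole, DMF, 0 °C
Reagents that add atoms: triethylsilyl chloride, CC[Si](Cl)(CC)CC
Why: Selective silylation of the primary alcohol; the hindered tertiary alcohol is left free for activation.

Step 5
Reactants: 7; 8 methyl chlorooxoacetate
Product: 9 cesium oxalate monoester of the tertiary d-alcohol (d-epimer mixture)
Conditions: 8, pyridine, DMAP, CH2Cl2, 0 °C; then CsOH·H2O, MeOH, rt (one pot; the methyl oxalate is not isolated)
Reagents that add atoms: methyl chlorooxoacetate, COC(=O)C(=O)Cl; cesium hydroxide, [Cs+].[OH-]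
Why: Acylation followed by ester saponification gives the redox-active tertiary alkyl oxalate used for photoredox deoxygenation.

Step 6
Reactants: 9; 10 allyl phenyl sulfone
Product: 11 C=CC[C@@]2(C)CC[C@@](OTES)(iPr)[C@@H]2CH2OTES. The allyl group is trans to CH2OTES, so it is cis to iPr; CH2OTES is cis to OTES.
Conditions: 10 (3 equiv), Ir[dF(CF3)ppy]2(dtbbpy)PF6 (1 mol%), DMF, blue LEDs, rt
Reagents that add atoms: allyl phenyl sulfone, C=CCS(=O)(=O)c1ccccc1
Why: Proposed new method: excited Ir(III) oxidises the oxalate, and loss of two CO2 gives a planar tertiary cyclopentyl radical. Allyl sulfone adds in an addition–fragmentation sequence, and PhSO2• is reduced back to PhSO2−, so the cycle is redox-neutral. The radical is flanked by a stereocentre carrying CH2OTES and a 1,3-related OTES group. Both shield the top face, so the allyl group arrives from the face anti to CH2OTES and the quaternary centre is set by relay from the aldol-derived centre. Closest known reaction: photoredox tert-alkyl oxalate Giese/allylation; it has not been shown on this hindered, vicinally substituted cyclopentyl radical.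

Step 7
Reactants: 11
Product: 12 diol: CH2OH and tertiary C-OH, with allyl and methyl on the quaternary carbon
Conditions: TBAF, THF, 45 °C
Reagents that add atoms: none
Why: Fluoride removes both TES groups. No carbonyl is present, so nothing epimerises.

Step 8
Reactants: 12
Product: 13 β-hydroxy aldehyde (CHO trans to allyl and iPr, cis to OH)
Conditions: Dess–Martin periodinane, NaHCO3, CH2Cl2, 0 °C; used crude
Reagents that add atoms: none
Why: DMP oxidises only the primary alcohol. The aldehyde-bearing carbon keeps the thermodynamically favoured trans arrangement relative to the bulky allyl and iPr groups.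

Step 9
Reactants: 13; 14 methallyl bromide
Product: 15 diene diol with a CH(OH)CH2C(CH3)=CH2 side chain
Conditions: 14, In powder, THF/sat. aq. NH4Cl, rt
Reagents that add atoms: methallyl bromide, CC(=C)CBr
Why: Indium Barbier (allylmetal) addition under β-hydroxy chelation between the tertiary alkoxide and the aldehyde oxygen. The nucleophile attacks the face anti to the quaternary neighbour and syn to the ring-fusion H, which gives the carbinol configuration of the target.

Step 10
Reactants: 15
Product: 16 jaeschkeanadiol (ferutinol)
Conditions: Hoveyda–Grubbs II (10 mol%), toluene (3 mM), 80 °C, N2 sparge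
Reagents that add atoms: none
Why: Ring-closing metathesis of the allyl and methallyl termini forms the cycloheptene with a trisubstituted, methyl-bearing ring alkene. No stereocentre is altered.

Step 11
Reactants: 16; 17 4-acetoxybenzoyl chloride
Product: 18 4-acetoxybenzoate of 16
Conditions: 17, DMAP, pyridine, CH2Cl2, 0 °C → rt
Reagents that add atoms: 4-acetoxybenzoyl chloride, CC(=O)Oc1ccc(cc1)C(Cl)=O
Why: Acylation occurs at the secondary alcohol with retention; the tertiary alcohol is too hindered to react.

Step 12
Reactants: 18
Product: 19 ferutinine
Conditions: NH2NH2·AcOH, DMF, rt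
Reagents that add atoms: none
Why: Hydrazinolysis cleaves the labile aryl acetate and leaves the hindered alkyl benzoate intact.

**Compound list**

1 | (S)-terpinen-4-ol | CC1=CC[C@](O)(C(C)C)CC1 | starting material
2 | triethylsilyl triflate | CC[Si](CC)(CC)OS(=O)(=O)C(F)(F)F | starting material
3 | (S)-terpinen-4-ol TES ether | CC1=CC[C@](O[Si](CC)(CC)CC)(C(C)C)CC1 | intermediate
4 | (S)-3-isopropyl-6-oxo-3-(triethylsilyloxy)heptanal | CC(=O)CC[C@@](O[Si](CC)(CC)CC)(C(C)C)CC=O | intermediate
5 | cyclopentane diol (d-epimer mixture) | CC1(O)CC[C@@](O[Si](CC)(CC)CC)(C(C)C)[C@@H]1CO | intermediate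
6 | triethylsilyl chloride | CC[Si](Cl)(CC)CC | starting material
7 | primary TES ether of 5 | CC1(O)CC[C@@](O[Si](CC)(CC)CC)(C(C)C)[C@@H]1CO[Si](CC)(CC)CC | intermediate
8 | methyl chlorooxoacetate | COC(=O)C(=O)Cl | starting material
9 | cesium oxalate of 7 | [Cs+].[O-]C(=O)C(=O)OC1(C)CC[C@@](O[Si](CC)(CC)CC)(C(C)C)[C@@H]1CO[Si](CC)(CC)CC | intermediate
10 | allyl phenyl sulfone | C=CCS(=O)(=O)c1ccccc1 | starting material
11 | allylated bis-TES ether | C=CC[C@@]2(C)CC[C@@](O[Si](CC)(CC)CC)(C(C)C)[C@@H]2CO[Si](CC)(CC)CC | intermediate
12 | allylated diol | C=CC[C@@]2(C)CC[C@@](O)(C(C)C)[C@@H]2CO | intermediate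
13 | β-hydroxy aldehyde | C=CC[C@@]2(C)CC[C@@](O)(C(C)C)[C@@H]2C=O | intermediate
14 | methallyl bromide | CC(=C)CBr | starting material
15 | diene diol | C=CC[C@@]2(C)CC[C@@](O)(C(C)C)[C@@H]2[C@@H](O)CC(C)=C | intermediate
16 | jaeschkeanadiol (ferutinol) | CC1=CC[C@@]2(C)CC[C@@](O)(C(C)C)[C@@H]2[C@@H](O)C1 | intermediate
17 | 4-acetoxybenzoyl chloride | CC(=O)Oc1ccc(cc1)C(Cl)=O | starting material
18 | 4-acetoxybenzoate of 16 | CC1=CC[C@@]2(C)CC[C@@](O)(C(C)C)[C@@H]2[C@@H](OC(=O)c2ccc(OC(C)=O)cc2)C1 | intermediate
19 | ferutinine | CC1=CC[C@@]2(C)CC[C@@](O)(C(C)C)[C@@H]2[C@@H](OC(=O)c2ccc(O)cc2)C1 | target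

**Totals:** 12 steps; longest linear sequence 12 steps.

**Three steps most likely to fail**
1. **Step 6 (new photoredox allylation).** The tertiary radical is hindered and may be reduced or eliminate rather than allylate, or give poor diastereoselectivity.
   - Fallback: allylate the same tertiary radical by tin-chain chemistry. Convert the d-alcohol of 7 to its methyl oxalate or a thiocarbonylimidazolide, then treat with allyl-SnBu3 and AIBN in benzene at 80 °C.
2. **Step 3 (aldol/NaBH4).** The β-hydroxy aldehyde may dehydrate to the enal before reduction.
   - Fallback: push the aldol to the enal (pyrrolidine/AcOH, 60 °C). Install the quaternary centre by Lewis-acid conjugate allylation (allyl-TMS, TiCl4) on the TES-protected enal, separate the epimers at d, and rejoin the route at 13.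
3. **Step 9 (chelation-controlled methallylation).** The carbinol configuration may come out unselective.
   - Fallback: add methallyl-MgCl unselectively, carry out RCM, then oxidise to the 7-ring ketone with DMP. Reduce with Me4NBH(OAc)3, which is directed by the tertiary OH and delivers hydride from the face of that hydroxyl, to give 16.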